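**Retrosynthetic overview**
The strategy rests on the one bond between the two flavones. It joins C3 of ring C in the acacetin half (unit 1) to C6 of ring A in the apigenin half (unit 2). C3 is the central carbon of a latent 1,3-diketone and C6 lies between the C5 and C7 oxygens, so both carbons are innate nucleophiles and one must be inverted.
Disconnection 1 opens ring C of unit 1 at O1–C2, giving a 2-aryl-1,3-diketone whose ring A phenol is masked as a MOM ether; all other phenols are benzyl ethers.
Disconnection 2 (key C–C bond) cuts between the central diketone carbon and C6 of unit 2. This gives an enolisable diketone as the nucleophile and a flavon-6-yl lead triacetate (tetravalent lead) as the aryl cation equivalent.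
The lead reagent traces back through the stannane and the 6-iodide to apigenin. The diketone traces back by Claisen condensation to protected phloracetophenone and methyl 4-methoxybenzoate.
Only ring C of unit 1 is built, after the halves are joined; rings A, B and C of unit 2 and rings A and B of unit 1 are bought intact, and hydrogenolysis ends the route.

Key step: step 9

Assumption: the target SMILES carries no stereodescriptor, so the hindered C3–C6 biaryl axis is treated as undefined and is formed racemic.

Step 1
Reactants: 1 apigenin (5,7-dihydroxy-2-(4-hydroxyphenyl)-4H-chromen-4-one)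
Product: 2 7,4'-di-O-benzylapigenin (7-(benzyloxy)-2-[4-(benzyloxy)phenyl]-5-hydroxy-4H-chromen-4-one)
Conditions: BnBr (2.2 equiv), K2CO3 (2.5 equiv), DMF, rt
Reagents that add atoms: benzyl bromide, BrCc1ccccc1
Why: Williamson ether synthesis under a weak base, in which the acidic 7- and 4'-hydroxyls are alkylated while the 5-hydroxyl, held in a hydrogen bond to the C4 carbonyl, should stay free as long as the halide is limited.

Step 2
Reactants: 2 7,4'-di-O-benzylapigenin
Product: 3 6-iodo-7,4'-di-O-benzylapigenin (7-(benzyloxy)-2-[4-(benzyloxy)phenyl]-5-hydroxy-6-iodo-4H-chromen-4-one)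
Conditions: BnNMe3·ICl2 (1.1 equiv), CaCO3 (1.5 equiv), CH2Cl2–MeOH, rt
Reagents that add atoms: benzyltrimethylammonium dichloroiodate, C[N+](C)(C)Cc1ccccc1.Cl[I-]Cl
Why: Electrophilic aromatic iodination, relying on the known behaviour of 5-hydroxy-7-alkoxyflavones, which take up iodine at C6 next to the chelated hydroxyl (the 5-ethers react at C8), with CaCO3 consuming the HCl and the deactivated ring B expected to stay untouched.

Step 3
Reactants: 3 6-iodo-7,4'-di-O-benzylapigenin
Product: 4 6-iodo-5,7,4'-tris(benzyloxy)flavone (5,7-bis(benzyloxy)-2-[4-(benzyloxy)phenyl]-6-iodo-4H-chromen-4-one)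
Conditions: BnBr (1.5 equiv), K2CO3 (3 equiv), DMF, 65 °C
Reagents that add atoms: benzyl bromide, BrCc1ccccc1
Why: Williamson ether synthesis under forcing conditions, where heat and excess halide overcome the chelation and the flanking iodine, and the cap is needed so that no ortho-phenol of unit 2 can later attack the diketone.

Step 4
Reactants: 4 6-iodo-5,7,4'-tris(benzyloxy)flavone
Product: 5 6-(tributylstannyl)-5,7,4'-tris(benzyloxy)flavone (5,7-bis(benzyloxy)-2-[4-(benzyloxy)phenyl]-6-(tributylstannyl)-4H-chromen-4-one)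
Conditions: (Bu3Sn)2 (1.5 equiv), Pd(PPh3)4 (5 mol %), degassed 1,4-dioxane, 100 °C
Reagents that add atoms: hexabutylditin, CCCC[Sn](CCCC)(CCCC)[Sn](CCCC)(CCCC)CCCC
Why: Palladium-catalysed stannylation of an aryl iodide with a ditin (oxidative addition to zerovalent palladium, Sn–Sn transmetalation, reductive elimination), a neutral process known for alkoxy-substituted aryl iodides that leaves the chromone and the benzyl ethers alone.

Step 5
Reactants: 5 6-(tributylstannyl)-5,7,4'-tris(benzyloxy)flavone
Product: 6 flavon-6-yl lead triacetate ({5,7-bis(benzyloxy)-2-[4-(benzyloxy)phenyl]-4-oxo-4H-chromen-6-yl}lead triacetate)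
Conditions: Pb(OAc)4 (1.0 equiv, freed of AcOH in vacuo), Hg(OAc)2 (10 mol %), dry CHCl3, 40 °C, dark; Celite filtration, pentane trituration, used at once
Reagents that add atoms: lead tetraacetate, CC(=O)O[Pb](OC(C)=O)(OC(C)=O)OC(C)=O
Why: Mercury-catalysed tin–lead exchange (ipso electrophilic substitution at the C–Sn carbon), the standard entry to electron-rich aryllead triacetates, which places tetravalent lead exactly where the stannane stood.

Step 6
Reactants: 7 2,4,6-trihydroxyacetophenone
Product: 8 1-[2,4-bis(benzyloxy)-6-hydroxyphenyl]ethanone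
Conditions: BnBr (2.1 equiv), K2CO3 (2.2 equiv), DMF, 60 °C
Reagents that add atoms: benzyl bromide, BrCc1ccccc1
Why: Williamson ether synthesis with two equivalents of halide, in which one of the two equivalent ortho-hydroxyls remains hydrogen-bonded to the acetyl carbonyl and should be left free.

Step 7
Reactants: 8 1-[2,4-bis(benzyloxy)-6-hydroxyphenyl]ethanone
Product: 9 1-[2,4-bis(benzyloxy)-6-(methoxymethoxy)phenyl]ethanone
Conditions: NaH (1.2 equiv), MOMCl (1.3 equiv), DMF, 0 °C to rt
Reagents that add atoms: chloromethyl methyl ether, COCCl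
Why: O-alkylation of the sodium phenoxide to a MOM acetal, in which the strong base breaks the chelate and the mask is orthogonal to benzyl and falls under the acid used for ring closure.

Step 8
Reactants: 9 1-[2,4-bis(benzyloxy)-6-(methoxymethoxy)phenyl]ethanone + 10 methyl 4-methoxybenzoate
Product: 11 1-[2,4-bis(benzyloxy)-6-(methoxymethoxy)phenyl]-3-(4-methoxyphenyl)propane-1,3-dione (open form of unit 1)
Conditions: NaH (3 equiv), 10 (1.5 equiv), THF, reflux; AcOH quench at 0 °C
Reagents that add atoms: none
Why: Crossed Claisen condensation, in which only the ketone can enolise, the hindered ketone does not self-condense, and irreversible deprotonation of the product diketone drives the equilibrium.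

Step 9
Reactants: 11 1-[2,4-bis(benzyloxy)-6-(methoxymethoxy)phenyl]-3-(4-methoxyphenyl)propane-1,3-dione + 6 flavon-6-yl lead triacetate
Product: 13 2-(flavon-6-yl)-1,3-diketone (1-[2,4-bis(benzyloxy)-6-(methoxymethoxy)phenyl]-2-{5,7-bis(benzyloxy)-2-[4-(benzyloxy)phenyl]-4-oxo-4H-chromen-6-yl}-3-(4-methoxyphenyl)propane-1,3-dione; racemic at C2; keto–enol mixture), via aryl(enolato)lead diacetate 12 (not isolated)
Conditions: 6 (1.2 equiv), pyridine (3.6 equiv), dry ethanol-free CHCl3, 40 to 60 °C, argon, dark
Reagents that add atoms: none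
Why: Proposed new method: the enol of 11 should displace one acetate from the tetravalent lead of 6 (pyridine binds to lead and takes up the acetic acid) to give 12, and ligand coupling between the aryl ipso carbon and the central enolate carbon then forms the bond from the future C3 of unit 1 to C6 of unit 2 while lead departs as divalent Pb(OAc)2. The closest known reaction type is the Pinhey arylation of enolised β-dicarbonyl compounds (4-hydroxycoumarins, 3-activated chroman-4-ones, 2-substituted β-diketones) with di-ortho-alkoxy reagents such as 2,4,6-trimethoxyphenyllead triacetate, and what has not been shown is its use on an acyclic 1,3-diaryl-1,3-diketone bearing no substituent at the central carbon, a class whose chelated enol reacts sluggishly. No ring closes in this step. The central carbon of 13 is stereogenic only in the keto tautomer, nothing controls it, it forms racemic and it becomes the planar C3 in step 10. The step needs C- over O-arylation, which the carbon preference of ligand coupling on lead and the absence of any free phenol (MOM and benzyl ethers) should secure, and it needs monoarylation, which should follow because the first di-ortho-benzyloxy aryl group shields the remaining central C–H from a second bulky lead reagent. The site on unit 2 is not at issue here, since the C–Pb bond inherited from the C6 iodide fixes it.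

Step 10
Reactants: 13 2-(flavon-6-yl)-1,3-diketone
Product: 15 pentabenzyl biflavone (5,7-bis(benzyloxy)-3-{5,7-bis(benzyloxy)-2-[4-(benzyloxy)phenyl]-4-oxo-4H-chromen-6-yl}-2-(4-methoxyphenyl)-4H-chromen-4-one), via free-phenol diketone 14 (not isolated)
Conditions: conc. HCl (5 equiv), MeOH–THF, 50 °C
Reagents that add atoms: none
Why: Acid-catalysed acetal cleavage followed by cyclodehydration (the closing stage of a Baker–Venkataraman-type flavone synthesis), in which the phenol of 14 adds 6-exo-trig to the anisoyl carbonyl, the only carbonyl it can reach, and loss of water gives the pyranone and erases the stereocentre, while the much slower-cleaving benzyl ethers keep the oxygens of unit 2 from closing a benzofuran.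

Step 11
Reactants: 15 pentabenzyl biflavone
Product: 16 target CNP0273516.0 (5,7-dihydroxy-3-[5,7-dihydroxy-2-(4-hydroxyphenyl)-4-oxo-4H-chromen-6-yl]-2-(4-methoxyphenyl)-4H-chromen-4-one)
Conditions: H2 (1 atm), 10% Pd/C, THF–MeOH, rt
Reagents that add atoms: none
Why: Catalytic hydrogenolysis of benzyl aryl ethers, which should cleave all five O–CH2Ph bonds under one atmosphere of hydrogen while the aryl methyl ether is inert and the vinylogous-ester C2=C3 bonds of both chromones are reduced far more slowly.

**Compound list**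
1 | apigenin | O=c1cc(-c2ccc(O)cc2)oc2cc(O)cc(O)c12 | starting material
2 | 7-(benzyloxy)-2-[4-(benzyloxy)phenyl]-5-hydroxy-4H-chromen-4-one | O=c1cc(-c2ccc(OCc3ccccc3)cc2)oc2cc(OCc3ccccc3)cc(O)c12 | intermediate
3 | 7-(benzyloxy)-2-[4-(benzyloxy)phenyl]-5-hydroxy-6-iodo-4H-chromen-4-one | O=c1cc(-c2ccc(OCc3ccccc3)cc2)oc2cc(OCc3ccccc3)c(I)c(O)c12 | intermediate
4 | 5,7-bis(benzyloxy)-2-[4-(benzyloxy)phenyl]-6-iodo-4H-chromen-4-one | O=c1cc(-c2ccc(OCc3ccccc3)cc2)oc2cc(OCc3ccccc3)c(I)c(OCc3ccccc3)c12 | intermediate
5 | 5,7-bis(benzyloxy)-2-[4-(benzyloxy)phenyl]-6-(tributylstannyl)-4H-chromen-4-one | CCCC[Sn](CCCC)(CCCC)c1c(OCc2ccccc2)cc2oc(-c3ccc(OCc4ccccc4)cc3)cc(=O)c2c1OCc1ccccc1 | intermediate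
6 | {5,7-bis(benzyloxy)-2-[4-(benzyloxy)phenyl]-4-oxo-4H-chromen-6-yl}lead triacetate | CC(=O)O[Pb](OC(C)=O)(OC(C)=O)c1c(OCc2ccccc2)cc2oc(-c3ccc(OCc4ccccc4)cc3)cc(=O)c2c1OCc1ccccc1 | intermediate
7 | 2,4,6-trihydroxyacetophenone | CC(=O)c1c(O)cc(O)cc1O | starting material
8 | 1-[2,4-bis(benzyloxy)-6-hydroxyphenyl]ethanone | CC(=O)c1c(O)cc(OCc2ccccc2)cc1OCc1ccccc1 | intermediate
9 | 1-[2,4-bis(benzyloxy)-6-(methoxymethoxy)phenyl]ethanone | CC(=O)c1c(OCOC)cc(OCc2ccccc2)cc1OCc1ccccc1 | intermediate
10 | methyl 4-methoxybenzoate | COC(=O)c1ccc(OC)cc1 | starting material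
11 | 1-[2,4-bis(benzyloxy)-6-(methoxymethoxy)phenyl]-3-(4-methoxyphenyl)propane-1,3-dione | COCOc1cc(OCc2ccccc2)cc(OCc2ccccc2)c1C(=O)CC(=O)c1ccc(OC)cc1 | intermediate
12 | aryl(enolato)lead diacetate, the (Z)-enolate of 11 bound through oxygen to the flavon-6-yl-Pb(OAc)2 fragment (not isolated) | COCOc1cc(OCc2ccccc2)cc(OCc2ccccc2)c1C(=O)/C=C(\O[Pb](OC(C)=O)(OC(C)=O)c1c(OCc2ccccc2)cc2oc(-c3ccc(OCc4ccccc4)cc3)cc(=O)c2c1OCc1ccccc1)c1ccc(OC)cc1 | intermediate
13 | 1-[2,4-bis(benzyloxy)-6-(methoxymethoxy)phenyl]-2-{5,7-bis(benzyloxy)-2-[4-(benzyloxy)phenyl]-4-oxo-4H-chromen-6-yl}-3-(4-methoxyphenyl)propane-1,3-dione (racemic at C2) | COCOc1cc(OCc2ccccc2)cc(OCc2ccccc2)c1C(=O)C(C(=O)c1ccc(OC)cc1)c1c(OCc2ccccc2)cc2oc(-c3ccc(OCc4ccccc4)cc3)cc(=O)c2c1OCc1ccccc1 | intermediate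
14 | 1-[2,4-bis(benzyloxy)-6-hydroxyphenyl]-2-{5,7-bis(benzyloxy)-2-[4-(benzyloxy)phenyl]-4-oxo-4H-chromen-6-yl}-3-(4-methoxyphenyl)propane-1,3-dione (racemic at C2, not isolated) | Oc1cc(OCc2ccccc2)cc(OCc2ccccc2)c1C(=O)C(C(=O)c1ccc(OC)cc1)c1c(OCc2ccccc2)cc2oc(-c3ccc(OCc4ccccc4)cc3)cc(=O)c2c1OCc1ccccc1 | intermediate
15 | 5,7-bis(benzyloxy)-3-{5,7-bis(benzyloxy)-2-[4-(benzyloxy)phenyl]-4-oxo-4H-chromen-6-yl}-2-(4-methoxyphenyl)-4H-chromen-4-one (racemic axis) | COc1ccc(-c2oc3cc(OCc4ccccc4)cc(OCc4ccccc4)c3c(=O)c2-c2c(OCc3ccccc3)cc3oc(-c4ccc(OCc5ccccc5)cc4)cc(=O)c3c2OCc2ccccc2)cc1 | intermediate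
16 | 5,7-dihydroxy-3-[5,7-dihydroxy-2-(4-hydroxyphenyl)-4-oxo-4H-chromen-6-yl]-2-(4-methoxyphenyl)-4H-chromen-4-one (CNP0273516.0) | COc1ccc(-c2oc3cc(O)cc(O)c3c(=O)c2-c2c(O)cc3oc(-c4ccc(O)cc4)cc(=O)c3c2O)cc1 | target

Total step count: 11
Longest linear sequence: 8 steps (steps 1–5, then 9–11, from apigenin)

**Steps most likely to fail**

1. Step 9 (Proposed new method).
   - Risk: Ligand exchange of the strongly chelated enol at lead, or the coupling that follows, may be slower than decay of the lead reagent by protodeplumbation and acetate transfer. Acetoxylation of the diketone by traces of Pb(OAc)4 may also compete.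
   - Fallback: This uses known chemistry, closes ring C before the union and replaces lead by palladium. It sets out from 11, draws on iodide 4, and comes back to the route at 15.
   - Route: Treating 11 with HCl in MeOH–THF at 50 °C frees 1-[2,4-bis(benzyloxy)-6-hydroxyphenyl]-3-(4-methoxyphenyl)propane-1,3-dione F1, which cyclodehydrates in the same flask to 5,7-bis(benzyloxy)-2-(4-methoxyphenyl)-4H-chromen-4-one F2. Directed zincation of the only ring C hydrogen with TMPZnCl·LiCl in THF at rt gives 5,7-bis(benzyloxy)-3-(chlorozincio)-2-(4-methoxyphenyl)-4H-chromen-4-one F3. Negishi coupling of F3 with 4 (Pd2(dba)3, RuPhos, THF, 65 °C), a ligand system established for tetra-ortho-substituted biaryls, should give 15.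

2. Step 4.
   - Risk: Transmetalation of the bulky ditin at the di-ortho-benzyloxy arylpalladium iodide may be so slow that reductive deiodination and homocoupling take over.
   - Fallback: Boron replaces tin as the relay element to lead. It sets out from 4, bypasses 5, and comes back at 6.
   - Route: Miyaura borylation (B2pin2, PdCl2(dppf), KOAc, 1,4-dioxane, 90 °C) should give 5,7-bis(benzyloxy)-2-[4-(benzyloxy)phenyl]-6-(4,4,5,5-tetramethyl-1,3,2-dioxaborolan-2-yl)-4H-chromen-4-one F4. Oxidative removal of the pinacol (NaIO4, NH4OAc, acetone–water, rt) gives {5,7-bis(benzyloxy)-2-[4-(benzyloxy)phenyl]-4-oxo-4H-chromen-6-yl}boronic acid F5, which is used without storage because such acids protodeboronate easily. The known boron–lead exchange (Pb(OAc)4, Hg(OAc)2 10 mol %, CHCl3, 40 °C) then delivers 6.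

3. Step 11.
   - Risk: The benzyl ethers flanking the biaryl axis may be cleaved incompletely, or the C2=C3 bond of unit 2 may be saturated on the long exposure that five cleavages require.
   - Fallback: A non-reductive, Lewis-acid cleavage sets out from 15 and ends at 16.
   - Route: BCl3 (excess) with pentamethylbenzene as benzyl cation scavenger in CH2Cl2 at −78 °C, followed by methanol quench, should remove all five benzyl groups. It cannot touch the chromone double bonds, and at this temperature it should leave the unchelated 4'-methyl ether in place.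

**Further compounds**
F1 | step 9 | 1-[2,4-bis(benzyloxy)-6-hydroxyphenyl]-3-(4-methoxyphenyl)propane-1,3-dione | COc1ccc(C(=O)CC(=O)c2c(O)cc(OCc3ccccc3)cc2OCc2ccccc2)cc1
F2 | step 9 | 5,7-bis(benzyloxy)-2-(4-methoxyphenyl)-4H-chromen-4-one | COc1ccc(-c2cc(=O)c3c(OCc4ccccc4)cc(OCc4ccccc4)cc3o2)cc1
F3 | step 9 | 5,7-bis(benzyloxy)-3-(chlorozincio)-2-(4-methoxyphenyl)-4H-chromen-4-one | COc1ccc(-c2oc3cc(OCc4ccccc4)cc(OCc4ccccc4)c3c(=O)c2[Zn]Cl)cc1
F4 | step 4 | 5,7-bis(benzyloxy)-2-[4-(benzyloxy)phenyl]-6-(4,4,5,5-tetramethyl-1,3,2-dioxaborolan-2-yl)-4H-chromen-4-one | CC1(C)OB(OC1(C)C)c1c(OCc2ccccc2)cc2oc(-c3ccc(OCc4ccccc4)cc3)cc(=O)c2c1OCc1ccccc1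
F5 | step 4 | {5,7-bis(benzyloxy)-2-[4-(benzyloxy)phenyl]-4-oxo-4H-chromen-6-yl}boronic acid | OB(O)c1c(OCc2ccccc2)cc2oc(-c3ccc(OCc4ccccc4)cc3)cc(=O)c2c1OCc1ccccc1
F0 | step 11 | none | none
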